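The ring closure rests on cutting the C4–C5 bond of ring A: C4 is the quaternary gem-dimethyl carbon, and C5, its neighbour, lies α to the oxygenated C6 of ring B. In one operation a Lewis acid ionises a tertiary chloride at C4 and the C5 terminus of a ring B C6 enol silane captures the cation, closing ring A and setting the cis ring fusion at C5 under control of the quaternary C10. The precursor is a monocyclic ring B enol silane carrying the C9 allyl group, the quaternary C10 methyl and a 4-chloro-4-methylpentyl arm; its enolate regiochemistry is stored through hydrochlorination as an α-bromo ketone.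

Key step: step 6

Remarks on the chemistry:
- The target SMILES encodes a 5,10-cis-fused decalin (H5 and the C10 methyl on one face). Enol silane 13 and decalone 14 agree with it at C5, C9 and C10, so no structure had to be altered.
- Bicyclic compounds carry labdane numbering (ring A: C1–C5, C10; ring B: C5–C10; side chain C11–C16). "syn" and "anti" refer to the face of the C10 methyl group; all bicyclic compounds are cis-fused with H5 and the C9 substituent syn.
- Anhydrous HCl would protonate an enol silane (and adds to enol esters), so the alkene is hydrochlorinated while the enolate position is held as a C5 bromide; the enol silane is regenerated afterwards.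

Step 1
Reactants: 1 pent-4-enal; 2 methyl vinyl ketone
Product: 4 (S)-4-allylcyclohex-2-en-1-one, via keto aldehyde 3 (not isolated)
Conditions: (S)-α,α-diphenylprolinol trimethylsilyl ether (10 mol %), ethyl 3,4-dihydroxybenzoate (20 mol %), neat, 4 °C; then aq. KOH, n-Bu4NOH, THF–Et2O, reflux
Reagents that add atoms: none
Why: Enamine-mediated Michael addition of the aldehyde to the vinyl ketone should set the α-stereocentre by attack on the enamine face remote from the diphenyl(silyloxy)methyl group of the (S)-catalyst, and base-induced intramolecular aldol condensation of the keto aldehyde then closes ring B without touching that centre (organocatalytic Michael addition followed by aldol condensation).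

Step 2
Reactants: 4 (S)-4-allylcyclohex-2-en-1-one
Product: 6 (S)-4-allyl-3-methylcyclohex-2-en-1-one, via lithium enolate 5 (not isolated)
Conditions: Me2CuLi, Et2O, −78 → −30 °C; then PhS(Cl)=N-t-Bu, THF, −78 °C → rt
Reagents that add atoms: lithium dimethylcuprate, [Li+].C[Cu-]C
Why: Gilman conjugate addition places methyl on the β-carbon and the lithium enolate is dehydrogenated in the same flask by sulfur transfer and syn-elimination of the sulfenamide (Mukaiyama dehydrogenation), so the transient C3 centre is erased and only the allyl-bearing centre remains.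

Step 3
Reactants: 6 (S)-4-allyl-3-methylcyclohex-2-en-1-one; 7 5-bromo-2-methylpent-2-ene
Product: 10 (3S,4S)-4-allyl-2-bromo-3-methyl-3-(4-methylpent-3-en-1-yl)cyclohexan-1-one, via Grignard reagent 8 (not isolated), via enol silane 9 (not isolated)
Conditions: 7, Mg, THF, rt; then 6, CuBr·SMe2 (10 mol %), TMSCl, DMPU, THF, −78 → −30 °C; then NBS, −78 → 0 °C
Reagents that add atoms: N-bromosuccinimide, O=C1CCC(=O)N1Br
Why: Copper-catalysed, TMSCl-accelerated 1,4-addition of the Grignard reagent should create quaternary C10 with the new chain anti to the neighbouring allyl group (axial attack on the half-chair with pseudoaxial allyl, leaving methyl cis to allyl), and bromination of the regiodefined enol silane with NBS stores the C5 enolate position as an acid-stable α-bromo ketone (conjugate addition with enolate capture, then α-bromination).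

Step 4
Reactants: 10 (3S,4S)-4-allyl-2-bromo-3-methyl-3-(4-methylpent-3-en-1-yl)cyclohexan-1-one
Product: 11 (3S,4S)-4-allyl-2-bromo-3-(4-chloro-4-methylpentyl)-3-methylcyclohexan-1-one
Conditions: HCl (g), CH2Cl2, −78 → −30 °C
Reagents that add atoms: hydrogen chloride, Cl
Why: Markovnikov hydrochlorination should be fast for the trisubstituted alkene (tertiary cation) and negligible for the monosubstituted allyl alkene at low temperature, while the ketone and the C–Br bond are inert (electrophilic addition of HCl).

Step 5
Reactants: 11 (3S,4S)-4-allyl-2-bromo-3-(4-chloro-4-methylpentyl)-3-methylcyclohexan-1-one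
Product: 13 (3S,4S)-4-allyl-3-(4-chloro-4-methylpentyl)-3-methyl-1-(trimethylsilyloxy)cyclohex-1-ene, via zinc enolate 12 (not isolated)
Conditions: Zn dust, TMSCl, TMEDA, Et2O, 0 °C → rt; filtered and concentrated under argon, used crude
Reagents that add atoms: chlorotrimethylsilane, C[Si](C)(C)Cl
Why: Zinc inserts into the activated C–Br bond α to the carbonyl (Reformatsky-type zinc enolate) and TMSCl silylates oxygen, so the enol silane should form only towards C5, while the tertiary C–Cl bond is inert to zinc and TMEDA masks the Lewis acidity of the zinc halide (regiospecific reductive silylation of an α-bromo ketone).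

Step 6
Reactants: 13 (3S,4S)-4-allyl-3-(4-chloro-4-methylpentyl)-3-methyl-1-(trimethylsilyloxy)cyclohex-1-ene
Product: 14 cis-9-allyl-4,4,10-trimethyldecalin-6-one
Conditions: TiCl4 (1.1 equiv), CH2Cl2 (high dilution), −78 °C; cold aq. NaHCO3
Reagents that add atoms: none
Why: TiCl4 abstracts chloride from C4 to give a tertiary carbenium ion paired with TiCl5−, C5 of the enol silane attacks it, and chloride then removes silicon from the silyloxycarbenium ion to release the C6 ketone and TMSCl. The closest known reaction is the Lewis-acid α-tert-alkylation of silyl enol ethers with tertiary alkyl chlorides (Reetz alkylation), used here intramolecularly. Ring A closes in a six-membered exo mode onto the tethered cation with the enol double bond outside the new ring (6-enolexo closure). The new C5 stereocentre is controlled by quaternary C10: the C4–C5 bond has to form perpendicular to the enol plane, and a three-atom bridge from C10 can reach that trajectory only on the face opposite the C10 methyl (tether pseudoequatorial, methyl pseudoaxial in the chair-like array), so the fusion should be cis with H5, the C10 methyl and the C9 allyl group on one face. The step needs C5 and not C7 to be alkylated, which the regiodefined enol silane from step 5 secures, and it needs cation capture by the enol silane to beat proton loss and attack by the allyl alkene, which the high nucleophilicity of the enol silane and the six-membered transition state at −78 °C secure. The cis ketone is the kinetic product and is quenched cold so that C5 is not equilibrated through the enol.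

Step 7
Reactants: 14 cis-9-allyl-4,4,10-trimethyldecalin-6-one
Product: 16 9-allyl-4,4,10-trimethyl-cis-decal-7-en-6-one, via lithium enolate 15 (not isolated)
Conditions: LDA, THF, −78 °C; then PhS(Cl)=N-t-Bu, −78 °C → rt
Reagents that add atoms: none
Why: LDA should remove a C7 proton kinetically, because C5–H is a hindered methine between two quaternary carbons and the ring fusion is therefore not touched, and the lithium enolate is oxidised to the 7-en-6-one (Mukaiyama dehydrogenation).

Step 8
Reactants: 16 9-allyl-4,4,10-trimethyl-cis-decal-7-en-6-one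
Product: 18 9-allyl-4,4,8,10-tetramethyl-cis-decal-7-en-6-one, via lithium enolate 17 (not isolated)
Conditions: Me2CuLi, Et2O, −78 → −20 °C; then PhS(Cl)=N-t-Bu, THF, −78 °C → rt
Reagents that add atoms: lithium dimethylcuprate, [Li+].C[Cu-]C
Why: Gilman conjugate addition to C8 followed by in-flask Mukaiyama dehydrogenation of the enolate should give the β-methyl enone, and the C8 centre formed on the way is destroyed again, so its configuration is immaterial.

Step 9
Reactants: 18 9-allyl-4,4,8,10-tetramethyl-cis-decal-7-en-6-one
Product: 19 9-allyl-7,8-epoxy-4,4,8,10-tetramethyl-cis-decalin-6-one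
Conditions: 30% aq. H2O2, LiOH, MeOH, 0 °C
Reagents that add atoms: hydrogen peroxide, OO
Why: In this Weitz–Scheffer epoxidation hydroperoxide should add axially to C8 on the face opposite the adjacent pseudoaxial C9 allyl group and the enolate then closes the epoxide, which fixes C8 with oxygen anti and methyl syn, while the isolated allyl alkene is inert to the nucleophilic oxidant.

Step 10
Reactants: 19 9-allyl-7,8-epoxy-4,4,8,10-tetramethyl-cis-decalin-6-one
Product: 20 9-allyl-8-hydroxy-4,4,8,10-tetramethyl-cis-decalin-6-one
Conditions: SmI2, THF–MeOH, −90 °C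
Reagents that add atoms: none
Why: Two single-electron transfers from SmI2 to the ketone cleave the C7–O bond α to the carbonyl and methanol protonates the samarium enolate, so the C8–O bond and the C8 configuration stay intact (reductive opening of an α,β-epoxy ketone).

Step 11
Reactants: 20 9-allyl-8-hydroxy-4,4,8,10-tetramethyl-cis-decalin-6-one
Product: 21 9-allyl-4,4,8,10-tetramethyl-cis-decalin-6,8-diol
Conditions: Me4NBH(OAc)3, AcOH–MeCN, −30 °C
Reagents that add atoms: none
Why: Exchange of the C8 hydroxyl onto boron and intramolecular hydride delivery to the C6 carbonyl from the face of that hydroxyl should give the 1,3-anti diol, that is the C6 hydroxyl trans to the C8 hydroxyl (Evans–Saksena directed reduction).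

Step 12
Reactants: 21 9-allyl-4,4,8,10-tetramethyl-cis-decalin-6,8-diol
Product: 23 9-(3-hydroxypropyl)-4,4,8,10-tetramethyl-cis-decalin-6,8-diol, via alkylborane 22 (not isolated)
Conditions: 9-BBN (3 equiv), THF, 0 °C → rt; then NaOH, H2O2, 0 °C
Reagents that add atoms: hydrogen peroxide, OO
Why: 9-BBN adds boron to the terminal carbon of the monosubstituted alkene and alkaline peroxide replaces boron by hydroxyl, with no stereocentre formed (anti-Markovnikov hydroboration–oxidation).

Step 13
Reactants: 23 9-(3-hydroxypropyl)-4,4,8,10-tetramethyl-cis-decalin-6,8-diol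
Product: 24 3-(6,8-dihydroxy-4,4,8,10-tetramethyl-cis-decalin-9-yl)propanal
Conditions: TEMPO (10 mol %), PhI(OAc)2 (1.1 equiv), CH2Cl2, rt
Reagents that add atoms: none
Why: The oxoammonium species from TEMPO oxidises the primary alcohol much faster than the hindered secondary C6 alcohol, and with one equivalent of oxidant the reaction should stop at the aldehyde, which equilibrates with its C8–O lactol (chemoselective TEMPO oxidation).

Step 14
Reactants: 24 3-(6,8-dihydroxy-4,4,8,10-tetramethyl-cis-decalin-9-yl)propanal
Product: 25 9-(but-3-yn-1-yl)-4,4,8,10-tetramethyl-cis-decalin-6,8-diol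
Conditions: dimethyl (1-diazo-2-oxopropyl)phosphonate, K2CO3, MeOH, 0 °C → rt
Reagents that add atoms: dimethyl (1-diazo-2-oxopropyl)phosphonate, COP(=O)(OC)C(=[N+]=[N-])C(C)=O
Why: Methanolysis of the Ohira–Bestmann reagent gives the diazomethylphosphonate anion, which should convert the aldehyde (free or released from the lactol) into the terminal alkyne by olefination, loss of N2 and 1,2-hydride shift (Seyferth–Gilbert homologation).

Step 15
Reactants: 25 9-(but-3-yn-1-yl)-4,4,8,10-tetramethyl-cis-decalin-6,8-diol
Product: 27 (2E)-5-(6,8-dihydroxy-4,4,8,10-tetramethyl-cis-decalin-9-yl)-3-methylpent-2-enoic acid, via alkenylalane 26 (not isolated)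
Conditions: AlMe3 (5 equiv), Cp2ZrCl2 (25 mol %), CH2Cl2, 0 °C → rt; volatiles removed, THF–hexane; n-BuLi, −78 °C; then CO2, −78 → 0 °C; aq. HCl
Reagents that add atoms: trimethylaluminium, C[Al](C)C; carbon dioxide, O=C=O
Why: Zirconium-catalysed syn-carboalumination (Negishi carboalumination) places methyl on the internal alkyne carbon and aluminium on the terminal carbon cis to it, and carboxylation of the derived alanate with retention should give the (E)-3-methyl-2-enoic acid, the hydroxyl groups being carried as aluminium alkoxides.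

Step 16
Reactants: 27 (2E)-5-(6,8-dihydroxy-4,4,8,10-tetramethyl-cis-decalin-9-yl)-3-methylpent-2-enoic acid
Product: 29 (2E)-5-[(1S,2S,4S,4aS,8aR)-4-acetoxy-2-hydroxy-2,5,5,8a-tetramethyldecahydronaphthalen-1-yl]-3-methylpent-2-enoic acid, via mixed anhydride 28 (not isolated)
Conditions: Ac2O, pyridine, DMAP (cat.), CH2Cl2, 0 °C → rt; then aq. NaHCO3–THF, rt; acidified to pH 3
Reagents that add atoms: acetic anhydride, CC(=O)OC(C)=O
Why: DMAP-catalysed acylation should esterify the secondary C6 hydroxyl while the tertiary C8 hydroxyl is too hindered to react, and the mixed anhydride formed at the carboxyl group is hydrolysed in the aqueous bicarbonate stage (selective O-acetylation).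

Compound list
1 | pent-4-enal | C=CCCC=O | starting material
2 | methyl vinyl ketone (but-3-en-2-one) | CC(=O)C=C | starting material
3 | (S)-2-allyl-5-oxohexanal | O=C[C@H](CC=C)CCC(C)=O | intermediate
4 | (S)-4-allylcyclohex-2-en-1-one | O=C1C=C[C@H](CC=C)CC1 | intermediate
5 | lithium (3S,4S)-4-allyl-3-methylcyclohex-1-en-1-olate (methyl trans to allyl) | [Li]OC1=C[C@@H](C)[C@H](CC=C)CC1 | intermediate
6 | (S)-4-allyl-3-methylcyclohex-2-en-1-one | O=C1C=C(C)[C@H](CC=C)CC1 | intermediate
7 | 5-bromo-2-methylpent-2-ene | CC(C)=CCCBr | starting material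
8 | (4-methylpent-3-en-1-yl)magnesium bromide | CC(C)=CCC[Mg]Br | intermediate
9 | (3S,4S)-4-allyl-3-methyl-3-(4-methylpent-3-en-1-yl)-1-(trimethylsilyloxy)cyclohex-1-ene (methyl cis to allyl) | C[Si](C)(C)OC1=C[C@@](C)(CCC=C(C)C)[C@H](CC=C)CC1 | intermediate
10 | (3S,4S)-4-allyl-2-bromo-3-methyl-3-(4-methylpent-3-en-1-yl)cyclohexan-1-one (both C2 epimers) | O=C1C(Br)[C@@](C)(CCC=C(C)C)[C@H](CC=C)CC1 | intermediate
11 | (3S,4S)-4-allyl-2-bromo-3-(4-chloro-4-methylpentyl)-3-methylcyclohexan-1-one (both C2 epimers) | O=C1C(Br)[C@@](C)(CCCC(C)(C)Cl)[C@H](CC=C)CC1 | intermediate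
12 | bromozinc (3S,4S)-4-allyl-3-(4-chloro-4-methylpentyl)-3-methylcyclohex-1-en-1-olate | Br[Zn]OC1=C[C@@](C)(CCCC(C)(C)Cl)[C@H](CC=C)CC1 | intermediate
13 | (3S,4S)-4-allyl-3-(4-chloro-4-methylpentyl)-3-methyl-1-(trimethylsilyloxy)cyclohex-1-ene (methyl cis to allyl) | C=CC[C@@H]1CCC(O[Si](C)(C)C)=C[C@@]1(C)CCCC(C)(C)Cl | intermediate
14 | cis-9-allyl-4,4,10-trimethyldecalin-6-one, systematically (4S,4aS,8aS)-4-allyl-4a,8,8-trimethyloctahydronaphthalen-1(2H)-one (H5 and C9 allyl syn) | O=C1CC[C@@H](CC=C)[C@]2(C)CCCC(C)(C)[C@H]12 | intermediate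
15 | lithium 9-allyl-4,4,10-trimethyl-cis-decal-6-en-6-olate (C6–C7 enolate of 14) | [Li]OC1=CC[C@@H](CC=C)[C@]2(C)CCCC(C)(C)[C@H]12 | intermediate
16 | 9-allyl-4,4,10-trimethyl-cis-decal-7-en-6-one | O=C1C=C[C@@H](CC=C)[C@]2(C)CCCC(C)(C)[C@H]12 | intermediate
17 | lithium 9-allyl-4,4,8,10-tetramethyl-cis-decal-6-en-6-olate (8-methyl anti) | [Li]OC1=C[C@H](C)[C@@H](CC=C)[C@]2(C)CCCC(C)(C)[C@H]12 | intermediate
18 | 9-allyl-4,4,8,10-tetramethyl-cis-decal-7-en-6-one | O=C1C=C(C)[C@@H](CC=C)[C@]2(C)CCCC(C)(C)[C@H]12 | intermediate
19 | 9-allyl-7,8-epoxy-4,4,8,10-tetramethyl-cis-decalin-6-one (epoxide oxygen anti, 8-methyl syn) | O=C1[C@@H]2O[C@]2(C)[C@@H](CC=C)[C@]3(C)CCCC(C)(C)[C@H]13 | intermediate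
20 | 9-allyl-8-hydroxy-4,4,8,10-tetramethyl-cis-decalin-6-one (8-OH anti, 8-methyl syn) | O=C1C[C@](C)(O)[C@@H](CC=C)[C@]2(C)CCCC(C)(C)[C@H]12 | intermediate
21 | 9-allyl-4,4,8,10-tetramethyl-cis-decalin-6,8-diol (6-OH syn, 8-OH anti) | O[C@H]1C[C@](C)(O)[C@@H](CC=C)[C@]2(C)CCCC(C)(C)[C@H]12 | intermediate
22 | B-alkyl-9-borabicyclo[3.3.1]nonane formed from 21 at C13 | O[C@H]1C[C@](C)(O)[C@@H](CCCB3C4CCCC3CCC4)[C@]2(C)CCCC(C)(C)[C@H]12 | intermediate
23 | 9-(3-hydroxypropyl)-4,4,8,10-tetramethyl-cis-decalin-6,8-diol | O[C@H]1C[C@](C)(O)[C@@H](CCCO)[C@]2(C)CCCC(C)(C)[C@H]12 | intermediate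
24 | 3-(6,8-dihydroxy-4,4,8,10-tetramethyl-cis-decalin-9-yl)propanal (in equilibrium with its C8–O lactol) | O[C@H]1C[C@](C)(O)[C@@H](CCC=O)[C@]2(C)CCCC(C)(C)[C@H]12 | intermediate
25 | 9-(but-3-yn-1-yl)-4,4,8,10-tetramethyl-cis-decalin-6,8-diol | O[C@H]1C[C@](C)(O)[C@@H](CCC#C)[C@]2(C)CCCC(C)(C)[C@H]12 | intermediate
26 | (E)-alkenyldimethylalane from 25, both hydroxyls as dimethylaluminium alkoxides | C[Al](C)O[C@H]1C[C@](C)(O[Al](C)C)[C@@H](CC/C(C)=C/[Al](C)C)[C@]2(C)CCCC(C)(C)[C@H]12 | intermediate
27 | (2E)-5-(6,8-dihydroxy-4,4,8,10-tetramethyl-cis-decalin-9-yl)-3-methylpent-2-enoic acid | O[C@H]1C[C@](C)(O)[C@@H](CC/C(C)=C/C(=O)O)[C@]2(C)CCCC(C)(C)[C@H]12 | intermediate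
28 | mixed carboxylic–acetic anhydride of 29 | CC(=O)O[C@H]1C[C@](C)(O)[C@@H](CC/C(C)=C/C(=O)OC(C)=O)[C@]2(C)CCCC(C)(C)[C@H]12 | intermediate
29 | (2E)-5-[(1S,2S,4S,4aS,8aR)-4-acetoxy-2-hydroxy-2,5,5,8a-tetramethyldecahydronaphthalen-1-yl]-3-methylpent-2-enoic acid (6-OAc syn, 8-OH anti, 8-methyl syn) | CC(=O)O[C@H]1C[C@](C)(O)[C@@H](CC/C(C)=C/C(=O)O)[C@]2(C)CCCC(C)(C)[C@H]12 | target

Total step count: 16
Longest linear sequence: 16 steps (1 and 2 to 29); bromide 7 enters at step 3.

Steps most likely to fail

1. Step 6 (ring closure). What may go wrong: after ionisation the C4 cation loses a proton, or traces of HCl strip the labile trimethylsilyl group, faster than the hindered C5 terminus closes the ring. Fallback: the closure is moved to the enone oxidation level, where the enol silane is robust and its position is unambiguous. Setting out from 11, zinc in acetic acid removes the bromine to give (3R,4S)-4-allyl-3-(4-chloro-4-methylpentyl)-3-methylcyclohexan-1-one F1. Kinetic deprotonation at the unhindered CH2 (LDA, −78 °C) and Mukaiyama dehydrogenation give (4R,5R)-4-allyl-5-(4-chloro-4-methylpentyl)-5-methylcyclohex-2-en-1-one F2, in which only the CH2 next to the quaternary carbon remains for α′-deprotonation. LDA and TBSCl then give the isolable cross-conjugated dienol ether tert-butyl{[4-allyl-3-(4-chloro-4-methylpentyl)-3-methylcyclohexa-1,5-dien-1-yl]oxy}dimethylsilane F3. TiCl4 in CH2Cl2 at −78 °C should close ring A through the same C4–C5 bond and return the route at enone 16, so that steps 5 to 7 are bypassed.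

2. Step 9 (epoxidation). What may go wrong: hydroperoxide addition to the hindered β,β-disubstituted enone is slow, its facial selectivity at C8 erodes, or the basic medium enolises C5 and lets the ring fusion drift towards trans. Fallback: the C8 oxygen is introduced through boron. Setting out from 18, copper-catalysed conjugate borylation (CuCl, NaOt-Bu, Xantphos, B2pin2, MeOH, THF) should add boron to C8 anti to the C9 substituent and give 9-allyl-4,4,8,10-tetramethyl-8-(pinacolboryl)-cis-decalin-6-one F4. Oxidation with NaBO3 proceeds with retention and returns the route at 20, bypassing 19 and step 10 under nearly neutral conditions.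

3. Step 15 (carboalumination and carboxylation). What may go wrong: the aluminium alkoxides formed from the two free hydroxyl groups slow the carboalumination, or the alanate carboxylates poorly, so conversion to the acid stays incomplete. Fallback: the enoate is built by olefination of a methyl ketone. Setting out from 21, cross-metathesis with isopropenylboronic acid pinacol ester (second-generation Grubbs catalyst) gives 9-[3-(pinacolboryl)but-2-en-1-yl]-4,4,8,10-tetramethyl-cis-decalin-6,8-diol F5. NaBO3 oxidation gives 9-(3-oxobutyl)-4,4,8,10-tetramethyl-cis-decalin-6,8-diol F6. Horner–Wadsworth–Emmons reaction with triethyl phosphonoacetate and NaH gives ethyl (2E)-5-(6,8-dihydroxy-4,4,8,10-tetramethyl-cis-decalin-9-yl)-3-methylpent-2-enoate F7, the minor Z isomer being removed by chromatography. Saponification with LiOH returns the route at 27, so that steps 12 to 15 are bypassed.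

Further compounds
F1 | step 6 | (3R,4S)-4-allyl-3-(4-chloro-4-methylpentyl)-3-methylcyclohexan-1-one | O=C1C[C@@](C)(CCCC(C)(C)Cl)[C@H](CC=C)CC1
F2 | step 6 | (4R,5R)-4-allyl-5-(4-chloro-4-methylpentyl)-5-methylcyclohex-2-en-1-one | O=C1C[C@@](C)(CCCC(C)(C)Cl)[C@H](CC=C)C=C1
F3 | step 6 | tert-butyl{[4-allyl-3-(4-chloro-4-methylpentyl)-3-methylcyclohexa-1,5-dien-1-yl]oxy}dimethylsilane (stereocentres as in F2) | CC(C)(C)[Si](C)(C)OC1=C[C@@](C)(CCCC(C)(C)Cl)[C@H](CC=C)C=C1
F4 | step 9 | 9-allyl-4,4,8,10-tetramethyl-8-(pinacolboryl)-cis-decalin-6-one (boron anti) | O=C1C[C@](C)(B2OC(C)(C)C(C)(C)O2)[C@@H](CC=C)[C@]3(C)CCCC(C)(C)[C@H]13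
F5 | step 15 | 9-[3-(pinacolboryl)but-2-en-1-yl]-4,4,8,10-tetramethyl-cis-decalin-6,8-diol | O[C@H]1C[C@](C)(O)[C@@H](CC=C(C)B3OC(C)(C)C(C)(C)O3)[C@]2(C)CCCC(C)(C)[C@H]12
F6 | step 15 | 9-(3-oxobutyl)-4,4,8,10-tetramethyl-cis-decalin-6,8-diol | O[C@H]1C[C@](C)(O)[C@@H](CCC(C)=O)[C@]2(C)CCCC(C)(C)[C@H]12
F7 | step 15 | ethyl (2E)-5-(6,8-dihydroxy-4,4,8,10-tetramethyl-cis-decalin-9-yl)-3-methylpent-2-enoate | O[C@H]1C[C@](C)(O)[C@@H](CC/C(C)=C/C(=O)OCC)[C@]2(C)CCCC(C)(C)[C@H]12
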